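## Retrosynthetic overview
1. The oxirane is the only ring built and it is closed last. It is disconnected at both C–O bonds to the 1,1-disubstituted alkene 5, and the single stereocentre is set in that same flask.
2. The key step is a cinchona-alkaloid-catalysed Br+ transfer. The resident pentanoate carbonyl closes first to a transient dioxolan-2-ylium ring, water opens it, and a 3-exo SN2 then closes the oxirane.
3. Alkene 5 is disconnected at the aryl–vinyl bond into aryl bromide 2 and 2-boryl allyl pentanoate 4 (Suzuki–Miyaura).
4. Compound 2 comes from phenol-selective isobutyrylation of 1, and 4 from pentanoylation of 3. No protecting groups are used, and the benzylic OH stays free throughout.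

Assumption: 1 and 3 are taken as catalogue compounds; reagents that only deliver an acyl group, Br+ or O are treated as reagents and carry no number.

## Route

Step 1
Reactants: 1 2-bromo-5-(hydroxymethyl)phenol
Product: 2 2-bromo-5-(hydroxymethyl)phenyl 2-methylpropanoate
Conditions: i-PrCOCl (1.0 equiv), NaOH (1.05 equiv), n-Bu4NHSO4 (5 mol %), CH2Cl2/H2O, 0 °C, 30 min
Reagents that add atoms: isobutyryl chloride, CC(C)C(=O)Cl
Why: Schotten–Baumann (phase-transfer) O-acylation, in which one equivalent of NaOH ionises only the phenol (pKa about 8.5 against about 15 for the benzylic OH), so the phenoxide is acylated within minutes and the neutral primary alcohol stays free; no stereocentre is involved.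

Step 2
Reactants: 3 2-(4,4,5,5-tetramethyl-1,3,2-dioxaborolan-2-yl)prop-2-en-1-ol
Product: 4 2-(4,4,5,5-tetramethyl-1,3,2-dioxaborolan-2-yl)prop-2-en-1-yl pentanoate
Conditions: (n-BuCO)2O (1.2 equiv), Et3N (1.5 equiv), DMAP (5 mol %), CH2Cl2, 0 °C to rt
Reagents that add atoms: pentanoic anhydride, CCCCC(=O)OC(=O)CCCC
Why: DMAP-catalysed acyl transfer (Steglich-type esterification with an anhydride) onto an unhindered primary allylic alcohol, with the vinyl–B(pin) unit inert under these conditions.

Step 3
Reactants: 2 2-bromo-5-(hydroxymethyl)phenyl 2-methylpropanoate; 4 2-(4,4,5,5-tetramethyl-1,3,2-dioxaborolan-2-yl)prop-2-en-1-yl pentanoate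
Product: 5 2-[4-(hydroxymethyl)-2-(2-methylpropanoyloxy)phenyl]prop-2-en-1-yl pentanoate
Conditions: Pd(OAc)2 (2 mol %), SPhos (4 mol %), CsF (3 equiv), 1,4-dioxane, 50–60 °C
Reagents that add atoms: none
Why: Suzuki–Miyaura sp2–sp2 coupling, in which oxidative addition into Ar–Br and fast reductive elimination outrun the reversible ionisation of the allylic ester (a chemoselectivity known for 2-boryl allylic acetates), while anhydrous fluoride activates the boronate without hydroxide, so both esters and the free alcohol persist.

Step 4
Reactants: 5 2-[4-(hydroxymethyl)-2-(2-methylpropanoyloxy)phenyl]prop-2-en-1-yl pentanoate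
Product: 8 [(2R)-2-[4-(hydroxymethyl)-2-(2-methylpropanoyloxy)phenyl]oxiran-2-yl]methyl pentanoate, via dioxolan-2-ylium ion 6 (not isolated), via (S)-bromohydrin 7 (not isolated)
Conditions: (DHQ)2PHAL or (DHQD)2PHAL (10 mol %, the pseudoenantiomer giving the drawn configuration), TsOH·H2O (10 mol %), PhCONHBr (1.05 equiv), acetone/H2O 20:1, −30 °C; then K2CO3 (2 equiv) in H2O, 0 °C, 20 min
Reagents that add atoms: water, O; N-bromobenzamide, O=C(NBr)c1ccccc1 (its Br is found only in 6 and 7, not in 8)
Why: Proposed new method: an ester-relayed enantioselective bromofunctionalisation, in which the catalyst-bound N-bromoamide transfers Br+ to the terminal CH2 while the carbonyl O of the resident pentanoate closes 5-exo on the incipient tertiary benzylic cation (a unimolecular, anchimeric capture that should be faster and better organised in the chiral pocket than capture by bulk water), giving ion 6 with the C–O bond of the stereocentre already set; water then adds at C-2 and the ortho-acid collapses to bromohydrin 7 (any tertiary-ester isomer returns to the same alkoxide by 1,2-acyl shift under carbonate), and a 3-exo-tet SN2 at CH2Br closes the oxirane without touching the stereocentre; the alkaloid series is chosen to place O on the Si face of C-2, giving S in 6 and 7 and R in 8; the closest known reaction types are cinchona-dimer-catalysed halolactonisation of 4-aryl-4-pentenoic acids (of which 5 is the O-for-CH2 analogue), halocyclisation of N-(2-arylallyl)amides to oxazolines, aqueous bromohydroxylation of 2-arylallyl alcohols, and Woodward–Prévost neighbouring-ester participation.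

## Compound list
1 | 2-bromo-5-(hydroxymethyl)phenol | Oc1cc(CO)ccc1Br | starting material
2 | 2-bromo-5-(hydroxymethyl)phenyl 2-methylpropanoate | CC(C)C(=O)Oc1cc(CO)ccc1Br | intermediate
3 | 2-(4,4,5,5-tetramethyl-1,3,2-dioxaborolan-2-yl)prop-2-en-1-ol | OCC(=C)B1OC(C)(C)C(C)(C)O1 | starting material
4 | 2-(4,4,5,5-tetramethyl-1,3,2-dioxaborolan-2-yl)prop-2-en-1-yl pentanoate | CCCCC(=O)OCC(=C)B1OC(C)(C)C(C)(C)O1 | intermediate
5 | 2-[4-(hydroxymethyl)-2-(2-methylpropanoyloxy)phenyl]prop-2-en-1-yl pentanoate | CCCCC(=O)OCC(=C)c1ccc(CO)cc1OC(=O)C(C)C | intermediate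
6 | (4S)-4-(bromomethyl)-2-butyl-4-[4-(hydroxymethyl)-2-(2-methylpropanoyloxy)phenyl]-1,3-dioxolan-2-ylium | CCCCC1=[O+][C@@](CBr)(c2ccc(CO)cc2OC(=O)C(C)C)CO1 | intermediate
7 | (2S)-3-bromo-2-hydroxy-2-[4-(hydroxymethyl)-2-(2-methylpropanoyloxy)phenyl]propyl pentanoate | CCCCC(=O)OC[C@@](O)(c1ccc(CO)cc1OC(=O)C(C)C)CBr | intermediate
8 | [(2R)-2-[4-(hydroxymethyl)-2-(2-methylpropanoyloxy)phenyl]oxiran-2-yl]methyl pentanoate | CCCCC(=O)OC[C@@]1(c2ccc(CO)cc2OC(=O)C(C)C)CO1 | target

## Step count
- Total step count: 4. Step 4 is one flask with two stages.
- Longest linear sequence: 3 (1 → 2 → 5 → 8, or 3 → 4 → 5 → 8).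

## Three steps most likely to fail

**Step 4 (the proposed new step).**
- The ester has no H-bond donor next to the alkene, so the ee may be lower than in the acid, amide and alcohol series.
- The sense of induction must be checked by chiral HPLC and by rotation or ECD against the natural product.
- The ortho-isobutyrate carbonyl can compete through a six-membered participation.
- The tertiary alkoxide can take the isobutyryl group in the carbonate stage. Either of these last two events scrambles the acyl groups.
- Fallback: it sets out from 5 and comes back at 8, and it replaces the cation/alkoxide sequence by concerted oxygen transfer from a chiral dioxirane.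
  - The conditions are a glucose-derived N-aryl spiro-lactam (or oxazolidinone) ketone of the Shi type (30 mol %), Oxone, K2CO3/AcOH buffer at pH about 9, n-Bu4NHSO4, dioxane, −10 °C.
  - This is established chemistry for 1,1-disubstituted aryl alkenes, with ee up to the high 80s.
  - No cation or alkoxide is formed, so both esters and the benzylic alcohol are left alone.
  - The catalyst antipode (D- or L-glucose series) is fixed by a test run on 5.
  - No new compound is made.

**Step 3.**
- Fluoride at 50–60 °C may move the aryl isobutyrate onto the benzylic OH.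
- The α-substituted vinyl boronate may protodeboronate.
- Pd(0) may consume the allylic ester through a π-allyl complex once the bromide is used up.
- Fallback: it sets out from 2 and comes back at 5 by a base-free Stille coupling.
  - Propargyl alcohol is hydrostannylated α-selectively (Bu3SnH, Mo(CO)3(CNt-Bu)3 cat., THF, 55 °C) to 2-(tributylstannyl)prop-2-en-1-ol F1.
  - This is acylated with pentanoic anhydride, Et3N and DMAP to 2-(tributylstannyl)prop-2-en-1-yl pentanoate F2.
  - F2 is coupled with 2 (Pd(PPh3)4 5 mol %, CuI 10 mol %, DMF, 70 °C). No base or fluoride is present.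

**Step 1.**
- Over-acylation or partial acylation of the benzylic OH would give mixtures that are hard to separate.
- Fallback: it sets out from 1 and comes back at 2, and it removes the competing alcohol instead of relying on rate differences.
  - MnO2 (CH2Cl2, rt) gives 4-bromo-3-hydroxybenzaldehyde F3, which can also be bought.
  - i-PrCOCl and Et3N (CH2Cl2, 0 °C) give 2-bromo-5-formylphenyl 2-methylpropanoate F4.
  - NaBH4 (THF/H2O, −10 °C, short contact) reduces only the aldehyde to give 2.

## Further compounds
F0 | step 4 | none | none
F1 | step 3 | 2-(tributylstannyl)prop-2-en-1-ol | CCCC[Sn](CCCC)(CCCC)C(=C)CO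
F2 | step 3 | 2-(tributylstannyl)prop-2-en-1-yl pentanoate | CCCCC(=O)OCC(=C)[Sn](CCCC)(CCCC)CCCC
F3 | step 1 | 4-bromo-3-hydroxybenzaldehyde | O=Cc1ccc(Br)c(O)c1
F4 | step 1 | 2-bromo-5-formylphenyl 2-methylpropanoate | CC(C)C(=O)Oc1cc(C=O)ccc1Br
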